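Retrosynthetic overview
26 ⇐ ethylene enyne metathesis of alkyne 25 ⇐ Evans–Tishchenko reaction (CH3CHO) of β-hydroxy aldehyde 24, which makes C3–OAc and C19–OH together.
Ring A (C10–C1–C2–C3–C4–C5) ⇐ contraction of the seven-membered ring C10–C1–C2–C3–C19–C4–C5 of 22; the enabling feature is the trans-2,3-epoxy silyl ether C3(OTBS)–C19(H)–C4(CH3), whose tertiary oxirane carbon C4 is bonded to C5 of ring B, so that C3 shifts from C19 to C4 and C19 leaves the ring as the formyl group.
Seven-membered ring ⇐ ring-closing metathesis of the C5 isopropenyl group (C4, C18) with a (3R)-vinyl carbinol on the C10 chain; ring B with C5, C8, C9, C10 ⇐ (S)-carvone by double α′-alkylation, Wharton transposition, Eschenmoser–Claisen rearrangement and iodolactonization.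
Order of ring formation: ring B (from carvone), then the seven-membered carbocycle (step 12), then ring A by ring contraction (step 18).

Key step: step 18

Remark on the chemistry: labdane numbering is used for all intermediates (C1–C10 core, C11–C16 side chain, C17 on C8, C18 and C19 on C4, C20 on C10), and the target is read as a trans-decalin with H-5 anti to C20, with C11, O-8 and C19 on the H-5 face and O-3, C17 and C18 on the C20 face.

Step 1
Reactants: 1 (S)-(+)-carvone
Product: 2 trans-6-methylcarvone
Conditions: LiN(iPr)2 (LDA), THF, −78 °C; CH3I, −78 → 0 °C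
Reagents that add atoms: iodomethane, CI
Why: Kinetic deprotonation gives the cross-conjugated α′-enolate, which is C-methylated (enolate alkylation); the new centre forms mainly trans to isopropenyl but is re-enolised in step 2, so its configuration does not matter.

Step 2
Reactants: 2 trans-6-methylcarvone
Product: 3 6-allyl-6-methylcarvone
Conditions: LiN(iPr)2 (LDA), THF, −78 °C; allyl bromide, DMPU, −78 °C → rt
Reagents that add atoms: allyl bromide, C=CCBr
Why: Enolate alkylation of the re-formed α′-enolate, in which allyl bromide should approach anti to the adjacent isopropenyl group, placing allyl trans and methyl cis to isopropenyl at the quaternary centre (future C10).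

Step 3
Reactants: 3 6-allyl-6-methylcarvone
Product: 4 epoxy ketone
Conditions: 30% aq H2O2, NaOH (cat.), MeOH, 0 °C
Reagents that add atoms: hydrogen peroxide, OO
Why: Weitz–Scheffer nucleophilic epoxidation touches only the electron-poor enone double bond, and hydroperoxide should add to C7 anti to the C5 isopropenyl group as it does with carvone itself, putting the oxirane on the face that later carries O-8 and C11.

Step 4
Reactants: 4 epoxy ketone
Product: 6 transposed allylic alcohol, via epoxy hydrazone 5 (not isolated)
Conditions: N2H4·H2O, AcOH (cat.), MeOH, 0 °C → rt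
Reagents that add atoms: none
Why: Wharton transposition, in which the epoxy hydrazone opens to a vinyl diazene that loses N2 to give the C8=C9 alkene while the C7–O bond of the oxirane is kept, so C7–OH stays trans to isopropenyl.

Step 5
Reactants: 6 transposed allylic alcohol
Product: 8 C9 acetamide, via ketene N,O-acetal 7 (not isolated)
Conditions: CH3C(OCH3)2N(CH3)2, xylene, 140 °C
Reagents that add atoms: N,N-dimethylacetamide dimethyl acetal, COC(C)(OC)N(C)C
Why: Eschenmoser–Claisen rearrangement, in which the ketene N,O-acetal on O-7 undergoes a suprafacial [3,3] shift, so C11 is delivered to C9 on the face of the former C7–O bond (trans to isopropenyl, anti to C20) next to the quaternary C10.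

Step 6
Reactants: 8 C9 acetamide
Product: 10 iodolactone, via iminium lactone iodide 9 (not isolated)
Conditions: I2, THF/H2O, 0 °C → rt; aq NaHCO3/Na2S2O3 work-up
Reagents that add atoms: iodine, II; water, O
Why: Iodolactonization of the γ,δ-unsaturated amide, in which the amide oxygen can reach the tertiary C8 only on the face of C11 (5-exo, anti to the iodonium), fixing O-8 cis to C11 and C17 on the opposite face before the iminium ion is hydrolysed to the lactone.

Step 7
Reactants: 10 iodolactone
Product: 11 cis-fused γ-lactone
Conditions: Bu3SnH, AIBN (cat.), toluene, 80 °C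
Reagents that add atoms: none
Why: Radical chain dehalogenation removes the C7 iodine without touching the lactone or the two alkenes and creates no stereocentre.

Step 8
Reactants: 11 cis-fused γ-lactone
Product: 13 primary alcohol, via alkyldisiamylborane 12 (not isolated)
Conditions: [(CH3)2CHCH(CH3)]2BH (made in the flask from BH3·THF and 2-methylbut-2-ene), THF, 0 °C; then 30% H2O2, pH 7 phosphate buffer, 0 °C → rt
Reagents that add atoms: hydrogen peroxide, OO
Why: Hydroboration–oxidation with the hindered dialkylborane is selective for the monosubstituted allyl double bond over the 1,1-disubstituted isopropenyl group and gives the anti-Markovnikov alcohol, while buffered peroxide spares the lactone.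

Step 9
Reactants: 13 primary alcohol
Product: 14 aldehyde
Conditions: Dess–Martin periodinane, CH2Cl2, 0 °C → rt
Reagents that add atoms: none
Why: Dess–Martin oxidation of the primary alcohol to the aldehyde under neutral conditions, with no stereocentre affected.

Step 10
Reactants: 14 aldehyde
Product: 15 (3R)-vinyl carbinol
Conditions: (CH2=CH)2Zn (salt-free solution prepared beforehand), (−)-3-exo-(dimethylamino)isoborneol (10 mol%), toluene, −20 → 0 °C; then H2O
Reagents that add atoms: divinylzinc, C=C[Zn]C=C
Why: Amino-alcohol-catalysed enantioselective addition of a vinylzinc reagent to an aldehyde, in which the ligand enantiomer chosen should deliver vinyl to the Si face and give the (3R) carbinol under reagent control, remote from the ring stereocentres.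

Step 11
Reactants: 15 (3R)-vinyl carbinol
Product: 16 TBS ether diene
Conditions: TBSCl, imidazole, DMF, rt
Reagents that add atoms: tert-butyldimethylsilyl chloride, CC(C)(C)[Si](C)(C)Cl
Why: Silylation of the secondary allylic alcohol installs the bulky group that later steers the epoxidation and sits on the migrating carbon in the key step.

Step 12
Reactants: 16 TBS ether diene
Product: 17 bicyclic cycloheptene lactone
Conditions: (H2IMes)(PCy3)Cl2Ru=CHPh (second-generation Grubbs catalyst, 5–10 mol%), toluene (high dilution), 80 °C
Reagents that add atoms: none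
Why: Ring-closing metathesis between the vinyl group and the isopropenyl group closes the seven-membered ring (trisubstituted C19=C4) trans-fused to ring B with loss of ethylene, and no stereocentre changes.

Step 13
Reactants: 17 bicyclic cycloheptene lactone
Product: 18 γ-lactol
Conditions: i-Bu2AlH, CH2Cl2, −78 °C; then aqueous work-up
Reagents that add atoms: none
Why: Partial reduction of the γ-lactone at low temperature stops at the tetrahedral aluminium hemiacetal and gives the lactol.

Step 14
Reactants: 18 γ-lactol
Product: 19 methyl enol ether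
Conditions: CH3OCH2PPh3Cl, KN(SiMe3)2, THF, 0 °C → rt
Reagents that add atoms: (methoxymethyl)triphenylphosphonium chloride, COC[P+](c1ccccc1)(c1ccccc1)c1ccccc1.[Cl-]
Why: Wittig methoxymethylenation of the ring-opened hydroxy aldehyde form of the lactol adds C13 as an enol ether and frees the tertiary C8 hydroxyl.

Step 15
Reactants: 19 methyl enol ether
Product: 20 δ-lactol
Conditions: pyridinium p-toluenesulfonate, acetone/H2O, 40 °C
Reagents that add atoms: water, O
Why: Mild acid hydrolysis of the enol ether gives the C13 aldehyde, which the cis C8 hydroxyl traps as the six-membered lactol, and the allylic silyl ether should survive the weak acid.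

Step 16
Reactants: 20 δ-lactol
Product: 21 alkyne
Conditions: dimethyl (1-diazo-2-oxopropyl)phosphonate, K2CO3, MeOH, 0 °C → rt
Reagents that add atoms: dimethyl (1-diazo-2-oxopropyl)phosphonate, COP(=O)(OC)C(=[N+]=[N-])C(C)=O
Why: Ohira–Bestmann (Seyferth–Gilbert) homologation of the aldehyde form of the lactol gives the terminal alkyne C13≡C16 and leaves the C8 hydroxyl free, without any leaving group at C12 that O-8 could displace to form a cyclic ether.

Step 17
Reactants: 21 alkyne
Product: 22 trans-epoxy silyl ether
Conditions: mCPBA, NaHCO3, CH2Cl2, 0 °C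
Reagents that add atoms: meta-chloroperoxybenzoic acid, OOC(=O)c1cccc(Cl)c1
Why: Prilezhaev epoxidation of the only alkene, in which the peracid should attack C19=C4 anti to the allylic OTBS group and anti to the C20 methyl group (both on the same face), giving the oxirane on the H-5 face while the alkyne stays inert.

Step 18
Reactants: 22 trans-epoxy silyl ether
Product: 23 β-siloxy aldehyde
Conditions: CH3Al(OAr)2 (methylaluminium bis(4-bromo-2,6-di-tert-butylphenoxide), 3 equiv), CH2Cl2, −78 → −20 °C; then H2O
Reagents that add atoms: none
Why: The bulky, oxophilic aluminium phenoxide binds the oxirane oxygen on the H-5 face and ionises the tertiary C4–O bond, whereupon ring carbon C3 (bearing OTBS) shifts from C19 to C4 on the C20 face while C19 collapses to the aluminium-bound aldehyde, so the seven-membered ring C10–C1–C2–C3–C19–C4–C5 contracts to ring A (C10–C1–C2–C3–C4–C5) and C19 becomes the exocyclic formyl group. The closest known reaction type is the rearrangement of 2,3-epoxy silyl ethers to β-siloxy aldehydes by anti 1,2-shift of the siloxy-bearing carbon under this same reagent, run here in its ring-contracting (Meinwald-type) mode. Ring A is therefore closed not by a cyclisation but by a suprafacial 1,2-alkyl shift (seven to six), the C3–C4 bond forming as the C3–C19 bond breaks. C4 is the only new stereocentre and is formed with inversion at the oxirane carbon, so the H-5-face epoxide from step 17 places C18 on the C20 face (axial) and the formyl carbon C19 on the H-5 face (equatorial), while C3 migrates with retention and keeps its OTBS on the C20 face (equatorial in ring A). The step needs C4–O rather than C19–O cleavage, which the tertiary versus secondary oxirane carbons secure, and shift of C3 rather than of H-19, which should follow from the preference of a siloxyalkyl group over hydride with this reagent and from the OTBS group lying anti to the aluminium-bound oxygen; the bulk of the reagent also disfavours proton loss to an allylic alcohol. One further equivalent of reagent is consumed by the free C8 hydroxyl, which is held as an inert aluminium alkoxide until work-up.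

Step 19
Reactants: 23 β-siloxy aldehyde
Product: 24 β-hydroxy aldehyde
Conditions: HF·pyridine, pyridine/THF, 0 °C → rt
Reagents that add atoms: none
Why: Fluoride desilylation under buffered acidic conditions frees the C3 hydroxyl without the base that could trigger retro-aldol cleavage of the α-quaternary β-hydroxy aldehyde.

Step 20
Reactants: 24 β-hydroxy aldehyde
Product: 25 3-acetoxy-19-hydroxy alkyne
Conditions: CH3CHO (excess), SmI2 (samarium diiodide, 0.3 equiv), THF, −10 °C
Reagents that add atoms: acetaldehyde, CC=O
Why: Evans–Tishchenko reaction, in which the C3 hydroxyl adds to acetaldehyde and the samarium-bound hemiacetal transfers hydride through a six-membered transition state to the neighbouring C19 aldehyde, so C19 becomes CH2OH and the acetyl group ends on O-3 in one redox-neutral step without creating a stereocentre.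

Step 21
Reactants: 25 3-acetoxy-19-hydroxy alkyne
Product: 26 target CNP0313672.1
Conditions: ethylene (1 atm), (H2IMes)(PCy3)Cl2Ru=CHPh (second-generation Grubbs catalyst, 5 mol%), toluene, 60–80 °C
Reagents that add atoms: ethylene, C=C
Why: Ethylene–alkyne cross enyne metathesis converts the terminal alkyne into the 2-substituted buta-1,3-diene (C13=C16 and C14=C15) under neutral conditions that tolerate the acetate and both free hydroxyls.

Compound list
1 | (S)-(+)-carvone, (5S)-2-methyl-5-(prop-1-en-2-yl)cyclohex-2-en-1-one | CC(=C)[C@H]1CC=C(C)C(=O)C1 | starting material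
2 | trans-6-methylcarvone: methyl at C6 trans to the isopropenyl group (major epimer; the cis epimer reacts on alike) | O=C1C(C)=CC[C@H](C(C)=C)[C@H]1C | intermediate
3 | 6-allyl-6-methylcarvone: quaternary C6 (future C10) with allyl trans and methyl cis to the C5 isopropenyl group | O=C1C(C)=CC[C@H](C(C)=C)[C@@]1(C)CC=C | intermediate
4 | 2,3-epoxide of 3 (future C8–C7 oxirane), oxirane oxygen trans to the isopropenyl group | O=C1[C@@]2(C)O[C@H]2C[C@H](C(C)=C)[C@@]1(C)CC=C | intermediate
5 | hydrazone of 4 at the ketone carbon (future C9); not isolated | NN=C1[C@@]2(C)O[C@H]2C[C@H](C(C)=C)[C@@]1(C)CC=C | intermediate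
6 | 4-allyl-2,4-dimethyl-5-(prop-1-en-2-yl)cyclohex-2-en-1-ol: C7–OH and allyl trans to isopropenyl, C8=C9 alkene | O[C@H]1C[C@H](C(C)=C)[C@@](C)(CC=C)C=C1C | intermediate
7 | 1-(dimethylamino)vinyl ether of 6 (ketene N,O-acetal); not isolated | C=C(N(C)C)O[C@H]1C[C@H](C(C)=C)[C@@](C)(CC=C)C=C1C | intermediate
8 | N,N-dimethylacetamide with the cyclohexene ring on its α-carbon (C11): C7=C8(CH3) alkene, C9–CH2CONMe2 and C10-allyl trans to isopropenyl, C20 cis to it | CN(C)C(=O)C[C@H]1C(C)=CC[C@H](C(C)=C)[C@@]1(C)CC=C | intermediate
9 | cyclic O-alkyl N,N-dimethyliminium iodide (iminium lactone) with C7–I; not isolated | C[N+](C)=C1C[C@H]2[C@@](C)(O1)[C@H](I)C[C@H](C(C)=C)[C@@]2(C)CC=C.[I-] | intermediate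
10 | iodolactone: cis-fused γ-lactone C12(=O)–O–C8 (O-8 cis to C11), C7–I anti to O-8 | O=C1C[C@H]2[C@@](C)(O1)[C@H](I)C[C@H](C(C)=C)[C@@]2(C)CC=C | intermediate
11 | cis-fused γ-lactone without iodine: C8 carries C17 and the lactone oxygen, C10 carries C20 and allyl, C5 carries isopropenyl | O=C1C[C@H]2[C@@](C)(O1)CC[C@H](C(C)=C)[C@@]2(C)CC=C | intermediate
12 | alkylbis(3-methylbutan-2-yl)borane from the allyl group of 11; not isolated | O=C1C[C@H]2[C@@](C)(O1)CC[C@H](C(C)=C)[C@@]2(C)CCCB(C(C)C(C)C)C(C)C(C)C | intermediate
13 | primary alcohol: C10–CH2CH2CH2OH (C1–C3) on lactone 11 | O=C1C[C@H]2[C@@](C)(O1)CC[C@H](C(C)=C)[C@@]2(C)CCCO | intermediate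
14 | aldehyde: C10–CH2CH2CHO (C3 aldehyde) | O=C1C[C@H]2[C@@](C)(O1)CC[C@H](C(C)=C)[C@@]2(C)CCC=O | intermediate
15 | (3R)-allylic alcohol: C10–CH2CH2CH(OH)CH=CH2 | O=C1C[C@H]2[C@@](C)(O1)CC[C@H](C(C)=C)[C@@]2(C)CC[C@@H](O)C=C | intermediate
16 | tert-butyldimethylsilyl ether of 15 | O=C1C[C@H]2[C@@](C)(O1)CC[C@H](C(C)=C)[C@@]2(C)CC[C@@H](O[Si](C)(C)C(C)(C)C)C=C | intermediate
17 | trans-fused bicyclo[5.4.0]undecene lactone: seven-membered ring C10–C1–C2–C3–C19=C4–C5, (3R)-OTBS on the C20 face, γ-lactone on ring B | O=C1C[C@H]2[C@@](C)(O1)CC[C@@H]3C(C)=C[C@H](O[Si](C)(C)C(C)(C)C)CC[C@@]23C | intermediate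
18 | γ-lactol from 17 (C12 hemiacetal, anomer mixture) | OC1C[C@H]2[C@@](C)(O1)CC[C@@H]3C(C)=C[C@H](O[Si](C)(C)C(C)(C)C)CC[C@@]23C | intermediate
19 | methyl enol ether C13H(OCH3)=C12H (E/Z mixture) with free tertiary C8–OH | COC=CC[C@H]1[C@@](C)(O)CC[C@@H]2C(C)=C[C@H](O[Si](C)(C)C(C)(C)C)CC[C@@]12C | intermediate
20 | δ-lactol: six-membered hemiacetal O-8–C13(OH)–C12–C11–C9–C8 (anomer mixture) | OC1CC[C@H]2[C@@](C)(O1)CC[C@@H]3C(C)=C[C@H](O[Si](C)(C)C(C)(C)C)CC[C@@]23C | intermediate
21 | alkyne: C9–CH2CH2C≡CH on the H-5 face, free C8–OH, C3–OTBS, C19=C4 in the seven-membered ring | C#CCC[C@H]1[C@@](C)(O)CC[C@@H]2C(C)=C[C@H](O[Si](C)(C)C(C)(C)C)CC[C@@]12C | intermediate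
22 | trans-epoxy silyl ether: C19–C4 oxirane on the H-5 face, C3–OTBS on the C20 face | C#CCC[C@H]1[C@@](C)(O)CC[C@@H]2[C@@]3(C)O[C@H]3[C@H](O[Si](C)(C)C(C)(C)C)CC[C@@]12C | intermediate
23 | β-siloxy aldehyde: trans-decalin with ring A formed, C4 carrying C18 (C20 face) and CHO (C19, H-5 face), C3–OTBS equatorial | C#CCC[C@@H]1[C@]2(C)CC[C@@H](O[Si](C)(C)C(C)(C)C)[C@](C)(C=O)[C@H]2CC[C@]1(C)O | intermediate
24 | β-hydroxy aldehyde: 3-hydroxy-19-oxo compound with free C8–OH and the butynyl side chain | C#CCC[C@@H]1[C@]2(C)CC[C@@H](O)[C@](C)(C=O)[C@H]2CC[C@]1(C)O | intermediate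
25 | 3-acetoxy-8,19-diol with the but-3-ynyl side chain at C9 | C#CCC[C@@H]1[C@]2(C)CC[C@@H](OC(C)=O)[C@](C)(CO)[C@H]2CC[C@]1(C)O | intermediate
26 | CNP0313672.1, 3-acetoxy-labda-13(16),14-diene-8,19-diol in the configuration given | C=CC(=C)CC[C@@H]1[C@]2(C)CC[C@@H](OC(C)=O)[C@](C)(CO)[C@H]2CC[C@]1(C)O | target

Total step count: 21. Longest linear sequence: 21 steps (fully linear from (S)-carvone).

Steps most likely to fail

Step 18. The C4 cation may be quenched by shift of H-19 instead of C3 (a C19 ketone without contraction) or by proton loss. The fallback uses the acyl-shift ring contraction of an epoxy ketone, a reaction type well established for 2,3-epoxy-3-methylcycloalkanones. It sets out from 21: Bu4NF in THF should give the free cycloheptenol F1, and MnO2 in CH2Cl2 the cycloheptenone F2. H2O2/NaOH in MeOH at 0 °C should then give the epoxy ketone F3 with the oxirane anti to C20. BF3·OEt2 (CH2Cl2, −78 → 0 °C) should contract the ring by 1,2-shift of the acyl carbon C3 from C19 to C4, with inversion at C4, to the β-keto aldehyde F4. NaBH4 (MeOH, 0 °C, axial attack at C3) would give the diol F5, and TEMPO/PhI(OAc)2 in CH2Cl2 should oxidise only the primary C19 alcohol, which returns to the route at 24.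

Step 4. Hydrazone formation at a ketone flanked by two fully substituted carbons may be slow, so that hydrazine opens the oxirane instead. The fallback replaces the diazene by a radical fragmentation and sets out from 4: NaBH4/CeCl3·7H2O in MeOH should give the epoxy alcohol F6, and NaH, CS2, then CH3I in THF the epoxy xanthate F7. Bu3SnH/AIBN (toluene, 80 °C) should then generate the C9 radical, whose oxirane opens at once to the C7 alkoxyl radical; hydrogen transfer returns to the route at 6.

Step 10. Facial discrimination in vinyl transfer to the unbranched aldehyde may be insufficient, and a C3 epimer would be carried into the wrong epoxide and acetate configuration. The fallback sets C3 on the ring by reagent-controlled ketone reduction and sets out from 14: CH2=CHMgBr (THF, −78 °C) should give the epimeric allylic alcohols F8, and ring-closing metathesis as in step 12 the cycloheptenols F9. MnO2 would give the cycloheptenone F10, and Corey–Bakshi–Shibata reduction ((S)-2-methyl-CBS-oxazaborolidine, BH3·SMe2, −30 °C, alkenyl as the large group) the single (3R)-cycloheptenol F11. TBSCl/imidazole then returns to the route at 17.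

Further compounds
F1 | step 18 | desilylated 21: (3R)-cyclohept-2-enol with free C3–OH and C8–OH | C#CCC[C@H]1[C@@](C)(O)CC[C@@H]2C(C)=C[C@H](O)CC[C@@]12C
F2 | step 18 | cycloheptenone: C3 ketone conjugated with C19=C4 | C#CCC[C@H]1[C@@](C)(O)CC[C@@H]2C(C)=CC(=O)CC[C@@]12C
F3 | step 18 | epoxy ketone: C19–C4 oxirane on the H-5 face, C3 ketone | C#CCC[C@H]1[C@@](C)(O)CC[C@@H]2[C@@]3(C)O[C@H]3C(=O)CC[C@@]12C
F4 | step 18 | β-keto aldehyde: ring A formed, C3 ketone, C4 carrying C18 (C20 face) and CHO (H-5 face) | C#CCC[C@@H]1[C@]2(C)CCC(=O)[C@](C)(C=O)[C@H]2CC[C@]1(C)O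
F5 | step 18 | 3,8,19-triol with the but-3-ynyl side chain (C3–OH equatorial, C20 face) | C#CCC[C@@H]1[C@]2(C)CC[C@@H](O)[C@](C)(CO)[C@H]2CC[C@]1(C)O
F6 | step 4 | epoxy alcohol from 4 (C9 carbinol, configuration at C9 not defined) | OC1[C@@]2(C)O[C@H]2C[C@H](C(C)=C)[C@@]1(C)CC=C
F7 | step 4 | S-methyl xanthate of F6 | CSC(=S)OC1[C@@]2(C)O[C@H]2C[C@H](C(C)=C)[C@@]1(C)CC=C
F8 | step 10 | allylic alcohols epimeric at C3 (C10–CH2CH2CH(OH)CH=CH2) | O=C1C[C@H]2[C@@](C)(O1)CC[C@H](C(C)=C)[C@@]2(C)CCC(O)C=C
F9 | step 10 | bicyclic cycloheptenols epimeric at C3 | O=C1C[C@H]2[C@@](C)(O1)CC[C@@H]3C(C)=CC(O)CC[C@@]23C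
F10 | step 10 | bicyclic cycloheptenone lactone (C3 ketone, C19=C4) | O=C1C[C@H]2[C@@](C)(O1)CC[C@@H]3C(C)=CC(=O)CC[C@@]23C
F11 | step 10 | (3R)-cycloheptenol lactone (free alcohol of 17) | O=C1C[C@H]2[C@@](C)(O1)CC[C@@H]3C(C)=C[C@H](O)CC[C@@]23C
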